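**Plan** (flavone numbering: O1, C2–C4, ring A C5–C8, ring B C1'–C6')

- Retrosynthesis: the C5 and C5' hydroxyls are masked as methyl and benzyl ethers. Ring C is cut at O1–C2 and C2=C3 into the purchased ring A acetophenone 13 and the ring B aldehyde 12. Ring B is cut at C5'–C6' (six-electron closure) and C1'–C2' (alkenyllithium addition), leading back to methyl semisquarate 3 and bromoacetal 4.
- Enabling feature: ring B has oxygen on C2' and C5' (para), a methoxy on C3', hydrogen on C4' and C6', and its only free hydroxyl on C5'. A 4-alkenyl-3,4-dimethoxycyclobutenone delivers exactly this pattern when its carbonyl carbon becomes C5'.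
- Forward order: squarate → semisquarate → cyclobutenone 7 → ring B (step 4) → aldehyde 12 → chalcone 14 → ring C (step 7) → deprotection. Ring A is bought intact.
- Stereochemistry: the target has no stereocentre. The racemic centres of 2 and 7 are erased in steps 2 and 4, and the (E) alkene of 14 ends inside ring C.

Key step: step 4

Assumption: 1-(6-hydroxy-2,3,4-trimethoxyphenyl)ethan-1-one (13) is taken as a catalogue compound, as are 1 and 4.

**Route**

Step 1
Reactants: 1 dimethyl squarate
Product: 2 rac-4-hydroxy-2,3-dimethoxycyclobut-2-en-1-one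
Conditions: LiAlH(OtBu)3, THF, −78 → 0 °C; then H2O
Reagents that add atoms: none
Why: Chemoselective 1,2-reduction, in which the bulky mono-hydride LiAlH(OtBu)3 should deliver one hydride to one of the two equivalent vinylogous ester carbonyls and stop at the alkoxide, the usual entry to semisquarates; the new centre is racemic and disappears in step 2.

Step 2
Reactants: 2 rac-4-hydroxy-2,3-dimethoxycyclobut-2-en-1-one
Product: 3 3-methoxycyclobut-3-ene-1,2-dione
Conditions: 12 M HCl (cat.), CH2Cl2, rt
Reagents that add atoms: water, O
Why: Acid-promoted ionisation of the allylic hydroxyl should give a methoxy-stabilised cyclobutenyl cation that takes up water at the distal methoxy carbon and loses methanol, a Stork–Danheiser-type 1,3-carbonyl transposition of a vinylogous ester.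

Step 3
Reactants: 3 3-methoxycyclobut-3-ene-1,2-dione; 4 2-bromo-3,3-diethoxyprop-1-ene
Product: 7 rac-4-(3,3-diethoxyprop-1-en-2-yl)-3,4-dimethoxycyclobut-2-en-1-one, via alkenyllithium 5 (not isolated), via lithium alkoxide 6 (not isolated)
Conditions: 4, n-BuLi, THF, −78 °C; cannulate into 3, THF, −78 °C; then MeOTf, −78 → 0 °C
Reagents that add atoms: methyl trifluoromethanesulfonate, COS(=O)(=O)C(F)(F)F
Why: Bromine–lithium exchange, then 1,2-addition of the alkenyllithium to the more electrophilic carbonyl (the one bonded to the methoxy-bearing carbon and not deactivated as a vinylogous ester), then Williamson-type O-methylation of the lithium alkoxide by methyl triflate in the same flask; the quaternary centre forms racemic and is erased in step 4.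

Step 4
Reactants: 7 rac-4-(3,3-diethoxyprop-1-en-2-yl)-3,4-dimethoxycyclobut-2-en-1-one
Product: 10 3-(diethoxymethyl)-4,5-dimethoxyphenol, via dienylketene 8 (not isolated), via cyclohexadienone 9 (not isolated)
Conditions: PhMe (0.01 M), 110 °C, Ar
Reagents that add atoms: none
Why: Heat should trigger conrotatory four-electron electrocyclic opening of the C1–C4 bond of 7, with the C4 methoxy group (an oxygen donor) turning outward so that the alkenyl group sits on the same side of the new double bond as the ketene in (Z)-dienylketene 8. A thermally allowed disrotatory six-electron electrocyclisation then joins the ketene carbon to the terminal CH2 of the propenyl unit (the C5'–C6' bond), closing ring B as the six-membered carbocycle of cyclohexadienone 9, which tautomerises irreversibly to phenol 10. The closest known reaction type is the thermal ring expansion of 4-alkenyl-4-alkoxycyclobutenones derived from squaric esters to hydroquinone monoethers. No stereocentre is created, and the single racemic centre of 7 becomes the aromatic C2'. The selectivity required is torquoselectivity (alkenyl inward), secured by the C4 oxygen substituent, while the substitution pattern is fixed by connectivity: ketene carbon to C5' (free OH), ring CH to C4', the two methoxy carbons to C3' and C2', the two vinyl carbons to C1' and C6'. High dilution should keep the monosubstituted ketene from intermolecular capture by phenol already formed.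

Step 5
Reactants: 10 3-(diethoxymethyl)-4,5-dimethoxyphenol
Product: 12 5-(benzyloxy)-2,3-dimethoxybenzaldehyde, via benzyl ether acetal 11 (not isolated)
Conditions: BnBr, K2CO3, DMF, rt; then 2 M HCl, THF, rt
Reagents that add atoms: benzyl bromide, BrCc1ccccc1; water, O
Why: Williamson etherification of the phenoxide (the acetal is inert to base), then acid-catalysed acetal hydrolysis in the same flask should free the aldehyde.

Step 6
Reactants: 12 5-(benzyloxy)-2,3-dimethoxybenzaldehyde; 13 1-(6-hydroxy-2,3,4-trimethoxyphenyl)ethan-1-one
Product: 14 (E)-3-[5-(benzyloxy)-2,3-dimethoxyphenyl]-1-(6-hydroxy-2,3,4-trimethoxyphenyl)prop-2-en-1-one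
Conditions: KOH, EtOH, rt; then 1 M HCl
Reagents that add atoms: none
Why: Claisen–Schmidt condensation of the acetophenone enolate with the non-enolisable aldehyde, where E1cB dehydration should give the thermodynamically favoured (E)-enone and form the future C2=C3 bond.

Step 7
Reactants: 14 (E)-3-[5-(benzyloxy)-2,3-dimethoxyphenyl]-1-(6-hydroxy-2,3,4-trimethoxyphenyl)prop-2-en-1-one
Product: 15 2-[5-(benzyloxy)-2,3-dimethoxyphenyl]-5,6,7-trimethoxy-4H-chromen-4-one
Conditions: I2 (10 mol%), DMSO, 130 °C
Reagents that add atoms: none
Why: Iodine-catalysed oxidative cyclisation of a 2'-hydroxychalcone, in which 6-endo oxa-Michael closure (O1–C2) gives the flavanone, α-iodination and loss of HI give the flavone, and DMSO re-oxidises the iodide.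

Step 8
Reactants: 15 2-[5-(benzyloxy)-2,3-dimethoxyphenyl]-5,6,7-trimethoxy-4H-chromen-4-one
Product: 16 5-hydroxy-2-(5-hydroxy-2,3-dimethoxyphenyl)-6,7-dimethoxy-4H-chromen-4-one
Conditions: BCl3, C6HMe5, CH2Cl2, −78 → 0 °C; then MeOH, H2O
Reagents that add atoms: none
Why: Lewis-acid ether cleavage, in which BCl3 should remove the aryl benzyl ether at low temperature with pentamethylbenzene trapping the benzyl cation, and on warming chelation to the C4 carbonyl should direct demethylation to the peri C5 ether only.

**Compound list**

1 | dimethyl squarate (3,4-dimethoxycyclobut-3-ene-1,2-dione) | COC1=C(OC)C(=O)C1=O | starting material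
2 | rac-4-hydroxy-2,3-dimethoxycyclobut-2-en-1-one | COC1=C(OC)C(O)C1=O | intermediate
3 | 3-methoxycyclobut-3-ene-1,2-dione (methyl semisquarate) | COC1=CC(=O)C1=O | intermediate
4 | 2-bromo-3,3-diethoxyprop-1-ene | CCOC(OCC)C(Br)=C | starting material
5 | (3,3-diethoxyprop-1-en-2-yl)lithium | [Li]C(=C)C(OCC)OCC | intermediate
6 | rac-lithium 1-(3,3-diethoxyprop-1-en-2-yl)-2-methoxy-4-oxocyclobut-2-en-1-olate | [Li+].[O-]C1(C(=C)C(OCC)OCC)C(OC)=CC1=O | intermediate
7 | rac-4-(3,3-diethoxyprop-1-en-2-yl)-3,4-dimethoxycyclobut-2-en-1-one | CCOC(OCC)C(=C)C1(OC)C(OC)=CC1=O | intermediate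
8 | (3Z)-5-(diethoxymethyl)-3,4-dimethoxyhexa-1,3,5-trien-1-one (dienylketene) | O=C=C/C(OC)=C(OC)\C(=C)C(OCC)OCC | intermediate
9 | 5-(diethoxymethyl)-3,4-dimethoxycyclohexa-2,4-dien-1-one | O=C1C=C(OC)C(OC)=C(C(OCC)OCC)C1 | intermediate
10 | 3-(diethoxymethyl)-4,5-dimethoxyphenol | CCOC(OCC)c1cc(O)cc(OC)c1OC | intermediate
11 | 1-(benzyloxy)-3-(diethoxymethyl)-4,5-dimethoxybenzene | CCOC(OCC)c1cc(OCc2ccccc2)cc(OC)c1OC | intermediate
12 | 5-(benzyloxy)-2,3-dimethoxybenzaldehyde | O=Cc1cc(OCc2ccccc2)cc(OC)c1OC | intermediate
13 | 1-(6-hydroxy-2,3,4-trimethoxyphenyl)ethan-1-one | CC(=O)c1c(O)cc(OC)c(OC)c1OC | starting material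
14 | (E)-3-[5-(benzyloxy)-2,3-dimethoxyphenyl]-1-(6-hydroxy-2,3,4-trimethoxyphenyl)prop-2-en-1-one | COc1cc(O)c(C(=O)/C=C/c2cc(OCc3ccccc3)cc(OC)c2OC)c(OC)c1OC | intermediate
15 | 2-[5-(benzyloxy)-2,3-dimethoxyphenyl]-5,6,7-trimethoxy-4H-chromen-4-one | COc1cc2oc(-c3cc(OCc4ccccc4)cc(OC)c3OC)cc(=O)c2c(OC)c1OC | intermediate
16 | 5-hydroxy-2-(5-hydroxy-2,3-dimethoxyphenyl)-6,7-dimethoxy-4H-chromen-4-one | COc1cc(O)cc(-c2cc(=O)c3c(O)c(OC)c(OC)cc3o2)c1OC | target

**Step count**

Total steps: 8. Longest linear sequence: 8 steps (1 → 16); compounds 4 and 13 enter as purchased partners.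

**Steps most likely to fail**

Step 3. O-Methylation of the crowded tertiary lithium alkoxide may lag behind its decay on warming, methyl triflate may be consumed by THF, and some addition may go to the vinylogous ester carbonyl. The fallback sets out from compounds 3 and 5 and comes back at compound 7. The adduct is quenched at −78 °C with aqueous NH4Cl and isolated as rac-4-(3,3-diethoxyprop-1-en-2-yl)-4-hydroxy-3-methoxycyclobut-2-en-1-one F1. This carbinol is then methylated without any alkoxide, using MeI and Ag2O in MeCN at rt in the dark, which should give 7.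

Step 4. Ring opening may be eroded in hot toluene by ionisation of the tertiary, doubly allylic C–OMe bond or by loss of ethanol from the neighbouring acetal, and the monosubstituted ketene may be captured intermolecularly before it cyclises. The fallback moves to the carbinol series of the same ring expansion, where hydroxyl is the outward-rotating donor and the two ring B oxygens are told apart afterwards. It sets out from compounds 3 and 5 and comes back at compound 12. The adduct is isolated as rac-4-(3,3-diethoxyprop-1-en-2-yl)-4-hydroxy-3-methoxycyclobut-2-en-1-one F1 (NH4Cl quench, no methylation) and heated in toluene under argon, which should give 2-(diethoxymethyl)-6-methoxybenzene-1,4-diol F2. Dilute HCl in THF should then give 2,5-dihydroxy-3-methoxybenzaldehyde F3. Its C2 hydroxyl is hydrogen-bonded to the aldehyde and flanked by the methoxy group, so BnBr with one equivalent of K2CO3 in acetone should benzylate only the C5 hydroxyl to 5-(benzyloxy)-2-hydroxy-3-methoxybenzaldehyde F4. MeI and K2CO3 in DMF then methylate the remaining hydroxyl to give 12.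

Step 8. After the C5 ether is cleaved, excess BCl3 may go on to the C6 ether or the ortho-dimethoxy pair of ring B, and the benzyl cation may alkylate the electron-rich ring B instead of the scavenger. The fallback separates the two cleavages and avoids the cation; it sets out from compound 15 and comes back at compound 16. Hydrogenolysis (H2, Pd/C, EtOAc, rt) should give 2-(5-hydroxy-2,3-dimethoxyphenyl)-5,6,7-trimethoxy-4H-chromen-4-one F5. AlCl3 in MeCN at 60 °C should then remove only the chelated C5 methyl group.

**Further compounds**

F1 | step 3 | rac-4-(3,3-diethoxyprop-1-en-2-yl)-4-hydroxy-3-methoxycyclobut-2-en-1-one | CCOC(OCC)C(=C)C1(O)C(OC)=CC1=O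
F2 | step 4 | 2-(diethoxymethyl)-6-methoxybenzene-1,4-diol | CCOC(OCC)c1cc(O)cc(OC)c1O
F3 | step 4 | 2,5-dihydroxy-3-methoxybenzaldehyde | O=Cc1cc(O)cc(OC)c1O
F4 | step 4 | 5-(benzyloxy)-2-hydroxy-3-methoxybenzaldehyde | O=Cc1cc(OCc2ccccc2)cc(OC)c1O
F5 | step 8 | 2-(5-hydroxy-2,3-dimethoxyphenyl)-5,6,7-trimethoxy-4H-chromen-4-one | COc1cc2oc(-c3cc(O)cc(OC)c3OC)cc(=O)c2c(OC)c1OC
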